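The trimer is cut at its two C4–C8 interflavan bonds into C4-activated epiafzelechin, C4-activated epicatechin and catechin, all as benzyl ethers. The pyran ring of the central unit (O1, C2, C3, C4, C4a, C8a) comes from a cis-2-aryl-3-(hydroxymethyl)-2,3-dihydrobenzofuran whose two stereocentres are set by an asymmetric Rh-carbenoid C–H insertion. The key step exploits the phloroglucinol-type A ring: its carbon C4a bridges C3 and the exocyclic CH2 as a phenonium ion and, under a reversible trifluoroacetate shuttle, shifts to CH2. In one operation the furan expands to the pyran, CH2 becomes C4 and the C3–O bond forms with inversion, giving the 2,3-cis (2R,3R) flavan-3-ol.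

Key step: step 8

Remark: (−)-epiafzelechin and (+)-catechin are taken as purchasable natural flavan-3-ols; the two A-ring oxygens of the central unit are carried as TIPS ethers through the C–H insertion, because an ortho benzyloxy group would offer the carbenoid a second benzylic C–H bond, and are exchanged for benzyl afterwards.

Step 1
Reactants: 1 2′,4′,6′-trihydroxyacetophenone
Product: 2 1-[2-hydroxy-4,6-bis(triisopropylsilyloxy)phenyl]ethanone
Conditions: TIPSCl (2.1 equiv), imidazole, DMF, 0 °C → rt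
Reagents that add atoms: triisopropylsilyl chloride, CC(C)[Si](Cl)(C(C)C)C(C)C
Why: Selective phenol silylation: the para and one ortho hydroxyl should react, while the last ortho hydroxyl is deactivated by its hydrogen bond to the acetyl group and by the bulk of TIPS.

Step 2
Reactants: 2 1-[2-hydroxy-4,6-bis(triisopropylsilyloxy)phenyl]ethanone; 3 [3,4-bis(benzyloxy)phenyl]methanol
Product: 4 1-[2-{[3,4-bis(benzyloxy)phenyl]methoxy}-4,6-bis(triisopropylsilyloxy)phenyl]ethanone
Conditions: PPh3, DIAD, THF, 0 °C → rt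
Reagents that add atoms: none
Why: Mitsunobu etherification of the chelated but acidic phenol with the primary benzylic alcohol runs under neutral conditions that leave the aryl silyl ethers intact.

Step 3
Reactants: 4 1-[2-{[3,4-bis(benzyloxy)phenyl]methoxy}-4,6-bis(triisopropylsilyloxy)phenyl]ethanone
Product: 5 methyl {2-{[3,4-bis(benzyloxy)phenyl]methoxy}-4,6-bis(triisopropylsilyloxy)phenyl}acetate
Conditions: Tl(NO3)3·3H2O, MeOH–HC(OMe)3, 0 °C → rt
Reagents that add atoms: methanol, CO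
Why: Thallium(III)-mediated oxidative rearrangement of an aryl methyl ketone (oxythallation of the enol ether, then 1,2-shift of the very electron-rich aryl group) should give the methyl arylacetate.

Step 4
Reactants: 5 methyl {2-{[3,4-bis(benzyloxy)phenyl]methoxy}-4,6-bis(triisopropylsilyloxy)phenyl}acetate
Product: 6 methyl diazo{2-{[3,4-bis(benzyloxy)phenyl]methoxy}-4,6-bis(triisopropylsilyloxy)phenyl}acetate
Conditions: p-ABSA, DBU, MeCN, 0 °C → rt
Reagents that add atoms: 4-acetamidobenzenesulfonyl azide, CC(=O)Nc1ccc(cc1)S(=O)(=O)N=[N+]=[N-]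
Why: Regitz diazo transfer from the sulfonyl azide to the DBU-generated ester enolate gives the aryldiazoacetate, and anhydrous DBU should not cleave TIPS aryl ethers.

Step 5
Reactants: 6 methyl diazo{2-{[3,4-bis(benzyloxy)phenyl]methoxy}-4,6-bis(triisopropylsilyloxy)phenyl}acetate
Product: 7 methyl (2S,3R)-2-[3,4-bis(benzyloxy)phenyl]-4,6-bis(triisopropylsilyloxy)-2,3-dihydro-1-benzofuran-3-carboxylate (2,3-cis)
Conditions: Rh2(PTTL)4 (enantiomer that gives the 2S,3R ester, 1 mol %), toluene, −60 °C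
Reagents that add atoms: none
Why: Intramolecular 1,5 C–H insertion of the donor/acceptor rhodium carbenoid into the benzylic ether C–H bond closes the dihydrofuran ring with kinetic cis selectivity; C2 and C3 are set together by the chiral dirhodium tert-leucinate, and the silyl ethers offer no competing C–H bond α to oxygen.

Step 6
Reactants: 7 methyl (2S,3R)-2-[3,4-bis(benzyloxy)phenyl]-4,6-bis(triisopropylsilyloxy)-2,3-dihydro-1-benzofuran-3-carboxylate
Product: 8 [(2S,3S)-2-[3,4-bis(benzyloxy)phenyl]-4,6-bis(triisopropylsilyloxy)-2,3-dihydro-1-benzofuran-3-yl]methanol (2,3-cis)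
Conditions: DIBAL-H, CH2Cl2, −78 → −40 °C
Reagents that add atoms: none
Why: Ester reduction with DIBAL-H at low temperature and without base should preserve the epimerisable cis C3 centre and the silyl ethers.

Step 7
Reactants: 8 [(2S,3S)-2-[3,4-bis(benzyloxy)phenyl]-4,6-bis(triisopropylsilyloxy)-2,3-dihydro-1-benzofuran-3-yl]methanol
Product: 10 [(2S,3S)-4,6-bis(benzyloxy)-2-[3,4-bis(benzyloxy)phenyl]-2,3-dihydro-1-benzofuran-3-yl]methanol, via dihydrobenzofuran bisphenol 9 (not isolated)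
Conditions: CsF, BnBr, DMF, rt → 40 °C
Reagents that add atoms: benzyl bromide, BrCc1ccccc1
Why: Fluoride-induced desilylation gives the caesium bisphenoxide, which undergoes Williamson O-benzylation in the same flask, while the aliphatic alcohol is not deprotonated by CsF and stays free.

Step 8
Reactants: 10 [(2S,3S)-4,6-bis(benzyloxy)-2-[3,4-bis(benzyloxy)phenyl]-2,3-dihydro-1-benzofuran-3-yl]methanol
Product: 13 5,7,3′,4′-tetra-O-benzyl-(−)-epicatechin [(2R,3R)-5,7-bis(benzyloxy)-2-[3,4-bis(benzyloxy)phenyl]chroman-3-ol], via primary trifluoroacetate 11 (not isolated), via chroman-3-yl trifluoroacetate 12 (not isolated)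
Conditions: TFAA, 2,6-lutidine, CH2Cl2, 0 °C; then HFIP, 40 °C; then K2CO3, MeOH, 0 °C
Reagents that add atoms: trifluoroacetic anhydride, O=C(OC(=O)C(F)(F)F)C(F)(F)F (through oxygen scrambling in the trifluoroacetate ion it supplies part of the O-3 oxygen; no other atom)
Why: Proposed new method: the primary trifluoroacetate 11 ionises in HFIP with anchimeric assistance of the 4,6-dibenzyloxy A ring to a spiro-cyclopropyl arenium (phenonium) ion pair in which aryl carbon C3a bridges C3 and the exocyclic CH2; return of trifluoroacetate to CH2 only regenerates 11, whereas return to C3 breaks the C3–C3a bond and gives the chroman ester 12, and since trifluoroacetate is both leaving group and nucleophile the esters should equilibrate towards 12 (loss of dihydrofuran strain and of the cis-eclipsed substituents, primary ester becomes secondary), after which methanolysis cleaves only the acyl–O bond. The closest known reaction types are the trifluoroacetic-anhydride-mediated ring expansion of prolinols to 3-hydroxypiperidines through aziridinium ions under thermodynamic control, the Demjanov-type 1,2-aryl shift of indan-1-ylmethyl cations to 2-tetralyl products, and the kinetically controlled reverse of the present change, the contraction of C3-activated flavan-3-ols to 3-substituted 2-aryl-2,3-dihydrobenzofurans. No ring is closed by cyclisation: the six-membered pyran ring arises from the five-membered furan ring by a 1,2-shift (Wagner–Meerwein type) of C3a from C3 to the exocyclic carbon, which becomes C4. C2 is not touched, and the carbinol centre C3 is set by backside entry of trifluoroacetate anti to the migrating aryl carbon (inversion at C3), so the cis relationship and absolute configuration of 10 map stereospecifically onto (2R,3R). The step needs ring-expanding over ring-retaining capture and an intact C2: the first is secured by reversibility (the kinetically preferred attack at CH2 is unproductive), the second by the lutidine buffer and by the slow ionisation of 12, which should keep O1 participation and proton loss from the bridged ion out of play.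

Step 9
Reactants: 13 5,7,3′,4′-tetra-O-benzyl-(−)-epicatechin
Product: 14 (2R,3R,4S)-5,7-bis(benzyloxy)-2-[3,4-bis(benzyloxy)phenyl]-4-(2-ethoxyethoxy)chroman-3-ol (4β ether)
Conditions: DDQ, 2-ethoxyethanol, CH2Cl2, rt
Reagents that add atoms: 2-ethoxyethanol, CCOCCO
Why: Benzylic oxidation: DDQ abstracts hydride from C4, and the A-ring-stabilised cation is trapped by the alcohol on the β face, anti to the 3-hydroxyl and 2-aryl groups, which sets C4 as 4S (3,4-trans).

Step 10
Reactants: 15 (+)-catechin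
Product: 16 5,7,3′,4′-tetra-O-benzyl-(+)-catechin [(2R,3S)]
Conditions: BnBr, K2CO3, DMF, 0 °C → rt
Reagents that add atoms: benzyl bromide, BrCc1ccccc1
Why: Williamson ether synthesis on the four phenols with carbonate as base, which does not ionise the secondary 3-hydroxyl.

Step 11
Reactants: 14 4β-(2-ethoxyethoxy) epicatechin electrophile; 16 5,7,3′,4′-tetra-O-benzyl-(+)-catechin (3 equiv)
Product: 17 octa-O-benzyl epicatechin-(4β→8)-catechin
Conditions: TMSOTf, CH2Cl2, −78 °C
Reagents that add atoms: none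
Why: TMSOTf ionises the C4 ether to the benzylic cation, which is captured in a Friedel–Crafts alkylation by C8 of 16 on the β face, anti to the 3-hydroxyl, so the upper C4 is set 4β (3,4-trans); the excess of 16 suppresses self-condensation of 14.

Step 12
Reactants: 18 (−)-epiafzelechin
Product: 19 5,7,4′-tri-O-benzyl-(−)-epiafzelechin [(2R,3R)]
Conditions: BnBr, K2CO3, DMF, 0 °C → rt
Reagents that add atoms: benzyl bromide, BrCc1ccccc1
Why: Williamson ether synthesis on the three phenols, the secondary 3-hydroxyl staying free under carbonate conditions.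

Step 13
Reactants: 19 5,7,4′-tri-O-benzyl-(−)-epiafzelechin
Product: 20 (2R,3R,4S)-5,7-bis(benzyloxy)-2-[4-(benzyloxy)phenyl]-4-(2-ethoxyethoxy)chroman-3-ol (4β ether)
Conditions: DDQ, 2-ethoxyethanol, CH2Cl2, rt
Reagents that add atoms: 2-ethoxyethanol, CCOCCO
Why: The same DDQ benzylic oxidation with trapping of the C4 cation on the β face, anti to the 3-hydroxyl and 2-aryl groups, sets C4 as 4S.

Step 14
Reactants: 20 4β-(2-ethoxyethoxy) epiafzelechin electrophile; 17 octa-O-benzyl epicatechin-(4β→8)-catechin (1.5–2 equiv)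
Product: 21 undeca-O-benzyl epiafzelechin-(4β→8)-epicatechin-(4β→8)-catechin
Conditions: TMSOTf, CH2Cl2, −78 °C
Reagents that add atoms: none
Why: The same Lewis-acid-mediated Friedel–Crafts interflavan coupling: the cation from 20 is attacked on its β face (anti to 3-OH, setting 4β) by C8 of the upper epicatechin unit of 17, the only unsubstituted C8 and the preferred site over the more hindered C6 positions.

Step 15
Reactants: 21 undeca-O-benzyl epiafzelechin-(4β→8)-epicatechin-(4β→8)-catechin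
Product: 22 epiafzelechin-(4β→8)-epicatechin-(4β→8)-catechin (CNP0158921.1)
Conditions: H2 (1 atm), Pd(OH)2/C, THF–MeOH–H2O, rt
Reagents that add atoms: none
Why: Catalytic hydrogenolysis cleaves all eleven benzyl ethers under neutral conditions and should leave the acid-sensitive interflavan bonds and all eight stereocentres unchanged.

Compound list

1 | 2′,4′,6′-trihydroxyacetophenone | CC(=O)c1c(O)cc(O)cc1O | starting material
2 | 1-[2-hydroxy-4,6-bis(triisopropylsilyloxy)phenyl]ethanone | CC(=O)c1c(O)cc(O[Si](C(C)C)(C(C)C)C(C)C)cc1O[Si](C(C)C)(C(C)C)C(C)C | intermediate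
3 | [3,4-bis(benzyloxy)phenyl]methanol | OCc1ccc(OCc2ccccc2)c(OCc2ccccc2)c1 | starting material
4 | 1-[2-{[3,4-bis(benzyloxy)phenyl]methoxy}-4,6-bis(triisopropylsilyloxy)phenyl]ethanone | CC(=O)c1c(OCc2ccc(OCc3ccccc3)c(OCc3ccccc3)c2)cc(O[Si](C(C)C)(C(C)C)C(C)C)cc1O[Si](C(C)C)(C(C)C)C(C)C | intermediate
5 | methyl {2-{[3,4-bis(benzyloxy)phenyl]methoxy}-4,6-bis(triisopropylsilyloxy)phenyl}acetate | COC(=O)Cc1c(OCc2ccc(OCc3ccccc3)c(OCc3ccccc3)c2)cc(O[Si](C(C)C)(C(C)C)C(C)C)cc1O[Si](C(C)C)(C(C)C)C(C)C | intermediate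
6 | methyl diazo{2-{[3,4-bis(benzyloxy)phenyl]methoxy}-4,6-bis(triisopropylsilyloxy)phenyl}acetate | COC(=O)C(=[N+]=[N-])c1c(OCc2ccc(OCc3ccccc3)c(OCc3ccccc3)c2)cc(O[Si](C(C)C)(C(C)C)C(C)C)cc1O[Si](C(C)C)(C(C)C)C(C)C | intermediate
7 | methyl (2S,3R)-2-[3,4-bis(benzyloxy)phenyl]-4,6-bis(triisopropylsilyloxy)-2,3-dihydro-1-benzofuran-3-carboxylate (cis) | COC(=O)[C@@H]1c2c(O[Si](C(C)C)(C(C)C)C(C)C)cc(O[Si](C(C)C)(C(C)C)C(C)C)cc2O[C@@H]1c1ccc(OCc2ccccc2)c(OCc2ccccc2)c1 | intermediate
8 | [(2S,3S)-2-[3,4-bis(benzyloxy)phenyl]-4,6-bis(triisopropylsilyloxy)-2,3-dihydro-1-benzofuran-3-yl]methanol (cis) | OC[C@@H]1c2c(O[Si](C(C)C)(C(C)C)C(C)C)cc(O[Si](C(C)C)(C(C)C)C(C)C)cc2O[C@@H]1c1ccc(OCc2ccccc2)c(OCc2ccccc2)c1 | intermediate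
9 | (2S,3S)-2-[3,4-bis(benzyloxy)phenyl]-3-(hydroxymethyl)-2,3-dihydro-1-benzofuran-4,6-diol (formed as caesium phenoxide, not isolated) | OC[C@@H]1c2c(O)cc(O)cc2O[C@@H]1c1ccc(OCc2ccccc2)c(OCc2ccccc2)c1 | intermediate
10 | [(2S,3S)-4,6-bis(benzyloxy)-2-[3,4-bis(benzyloxy)phenyl]-2,3-dihydro-1-benzofuran-3-yl]methanol (cis) | OC[C@@H]1c2c(OCc3ccccc3)cc(OCc3ccccc3)cc2O[C@@H]1c1ccc(OCc2ccccc2)c(OCc2ccccc2)c1 | intermediate
11 | [(2S,3S)-4,6-bis(benzyloxy)-2-[3,4-bis(benzyloxy)phenyl]-2,3-dihydro-1-benzofuran-3-yl]methyl trifluoroacetate (not isolated) | O=C(OC[C@@H]1c2c(OCc3ccccc3)cc(OCc3ccccc3)cc2O[C@@H]1c1ccc(OCc2ccccc2)c(OCc2ccccc2)c1)C(F)(F)F | intermediate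
12 | (2R,3R)-5,7-bis(benzyloxy)-2-[3,4-bis(benzyloxy)phenyl]chroman-3-yl trifluoroacetate (not isolated) | O=C(O[C@@H]1Cc2c(OCc3ccccc3)cc(OCc3ccccc3)cc2O[C@@H]1c1ccc(OCc2ccccc2)c(OCc2ccccc2)c1)C(F)(F)F | intermediate
13 | 5,7,3′,4′-tetra-O-benzyl-(−)-epicatechin, (2R,3R) | O[C@@H]1Cc2c(OCc3ccccc3)cc(OCc3ccccc3)cc2O[C@@H]1c1ccc(OCc2ccccc2)c(OCc2ccccc2)c1 | intermediate
14 | (2R,3R,4S)-5,7-bis(benzyloxy)-2-[3,4-bis(benzyloxy)phenyl]-4-(2-ethoxyethoxy)chroman-3-ol (4β) | O[C@@H]1[C@@H](OCCOCC)c2c(OCc3ccccc3)cc(OCc3ccccc3)cc2O[C@@H]1c1ccc(OCc2ccccc2)c(OCc2ccccc2)c1 | intermediate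
15 | (+)-catechin, (2R,3S) | O[C@H]1Cc2c(O)cc(O)cc2O[C@@H]1c1ccc(O)c(O)c1 | starting material
16 | 5,7,3′,4′-tetra-O-benzyl-(+)-catechin, (2R,3S) | O[C@H]1Cc2c(OCc3ccccc3)cc(OCc3ccccc3)cc2O[C@@H]1c1ccc(OCc2ccccc2)c(OCc2ccccc2)c1 | intermediate
17 | octa-O-benzyl epicatechin-(4β→8)-catechin | O(Cc1ccccc1)c1cc(OCc2ccccc2)c2c(c1)O[C@H](c1ccc(OCc3ccccc3)c(OCc3ccccc3)c1)[C@H](O)[C@H]2c1c(OCc2ccccc2)cc(OCc2ccccc2)c2c1O[C@H](c1ccc(OCc3ccccc3)c(OCc3ccccc3)c1)[C@@H](O)C2 | intermediate
18 | (−)-epiafzelechin, (2R,3R) | O[C@@H]1Cc2c(O)cc(O)cc2O[C@@H]1c1ccc(O)cc1 | starting material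
19 | 5,7,4′-tri-O-benzyl-(−)-epiafzelechin, (2R,3R) | O[C@@H]1Cc2c(OCc3ccccc3)cc(OCc3ccccc3)cc2O[C@@H]1c1ccc(OCc2ccccc2)cc1 | intermediate
20 | (2R,3R,4S)-5,7-bis(benzyloxy)-2-[4-(benzyloxy)phenyl]-4-(2-ethoxyethoxy)chroman-3-ol (4β) | O[C@@H]1[C@@H](OCCOCC)c2c(OCc3ccccc3)cc(OCc3ccccc3)cc2O[C@@H]1c1ccc(OCc2ccccc2)cc1 | intermediate
21 | undeca-O-benzyl epiafzelechin-(4β→8)-epicatechin-(4β→8)-catechin | O(Cc1ccccc1)c1cc(OCc2ccccc2)c2c(c1)O[C@H](c1ccc(OCc3ccccc3)cc1)[C@H](O)[C@H]2c1c(OCc2ccccc2)cc(OCc2ccccc2)c2c1O[C@H](c1ccc(OCc3ccccc3)c(OCc3ccccc3)c1)[C@H](O)[C@H]2c1c(OCc2ccccc2)cc(OCc2ccccc2)c2c1O[C@H](c1ccc(OCc3ccccc3)c(OCc3ccccc3)c1)[C@@H](O)C2 | intermediate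
22 | epiafzelechin-(4β→8)-epicatechin-(4β→8)-catechin (CNP0158921.1) | Oc1ccc([C@H]2Oc3cc(O)cc(O)c3[C@H](c3c(O)cc(O)c4c3O[C@H](c3ccc(O)c(O)c3)[C@H](O)[C@H]4c3c(O)cc(O)c4c3O[C@H](c3ccc(O)c(O)c3)[C@@H](O)C4)[C@H]2O)cc1 | target

Total step count: 15. Longest linear sequence: 12 (steps 1–9, 11, 14, 15).

Steps most likely to fail

1. Step 8 (proposed new method). The ion pair may collapse only at the exocyclic CH2, so that nothing changes; the trifluoroacetate may ionise too slowly; or the bridged ion may leak by proton loss or by O1 participation that epimerises C2. The fallback uses known chemistry, sets out from 7 and returns at 13. The potassium enolate of 7 (KHMDS, THF, −78 °C) is hydroxylated with 2-(phenylsulfonyl)-3-phenyloxaziridine to the tertiary α-hydroxy ester F1 (C3 configuration immaterial). LiBH4 reduces it to the 1,2-diol F2, and TsCl/pyridine sulfonylates the primary hydroxyl to the monotosylate F3. Et3Al (CH2Cl2, −78 → 0 °C) then triggers a Tiffeneau–Demjanov-type semipinacol ring expansion, in which the electron-rich aryl carbon should migrate in preference to C2, to the flavan-3-one F4. L-Selectride (THF, −78 °C) attacks anti to the 2-aryl group and should give the 2,3-cis silyl-protected epicatechin F5. CsF/BnBr as in step 7 passes through the bisphenol F6 and delivers 13.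

2. Step 5. Enantio-induction or cis selectivity may be insufficient with the di-ortho-substituted, very electron-rich aryl carbenoid, and carbene dimerisation may compete. The fallback sets out from 6 and returns at 7. Cyclisation with the achiral, bulky Rh2(O2CCPh3)4, which should keep the kinetic cis preference, gives the racemic cis ester, that is 7 together with its enantiomer, the (2R,3S) ester F7. The two are separated by preparative HPLC on a polysaccharide chiral phase, F7 is discarded and 7 goes on to step 6.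

3. Step 3. The acid released from Tl(III) may cleave the electron-rich benzyl aryl ether, the oxidant may attack the trioxygenated ring, and the hindered ketone may enolise too slowly. The fallback sets out from 4 and returns at 6, bypassing steps 3 and 4. Riley oxidation (SeO2, pyridine, 90 °C) gives the arylglyoxylic acid F8. TMSCHN2 (toluene–MeOH) gives the methyl arylglyoxylate F9, and TsNHNH2 (MeOH, 50 °C) gives the tosylhydrazone F10. DBU (CH2Cl2, rt, Bamford–Stevens) then eliminates sulfinate to give the diazo ester 6.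

Further compounds

F1 | step 8 | methyl (2R)-2-[3,4-bis(benzyloxy)phenyl]-3-hydroxy-4,6-bis(triisopropylsilyloxy)-2,3-dihydro-1-benzofuran-3-carboxylate (2-aryl configuration as in 7, C3 epimers) | COC(=O)C1(O)c2c(O[Si](C(C)C)(C(C)C)C(C)C)cc(O[Si](C(C)C)(C(C)C)C(C)C)cc2O[C@@H]1c1ccc(OCc2ccccc2)c(OCc2ccccc2)c1
F2 | step 8 | 2-[3,4-bis(benzyloxy)phenyl]-3-(hydroxymethyl)-4,6-bis(triisopropylsilyloxy)-2,3-dihydro-1-benzofuran-3-ol (2-aryl configuration as in 7) | OCC1(O)c2c(O[Si](C(C)C)(C(C)C)C(C)C)cc(O[Si](C(C)C)(C(C)C)C(C)C)cc2O[C@@H]1c1ccc(OCc2ccccc2)c(OCc2ccccc2)c1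
F3 | step 8 | {2-[3,4-bis(benzyloxy)phenyl]-3-hydroxy-4,6-bis(triisopropylsilyloxy)-2,3-dihydro-1-benzofuran-3-yl}methyl 4-methylbenzenesulfonate | Cc1ccc(cc1)S(=O)(=O)OCC1(O)c2c(O[Si](C(C)C)(C(C)C)C(C)C)cc(O[Si](C(C)C)(C(C)C)C(C)C)cc2O[C@@H]1c1ccc(OCc2ccccc2)c(OCc2ccccc2)c1
F4 | step 8 | (2R)-2-[3,4-bis(benzyloxy)phenyl]-5,7-bis(triisopropylsilyloxy)chroman-3-one | O=C1Cc2c(O[Si](C(C)C)(C(C)C)C(C)C)cc(O[Si](C(C)C)(C(C)C)C(C)C)cc2O[C@@H]1c1ccc(OCc2ccccc2)c(OCc2ccccc2)c1
F5 | step 8 | (2R,3R)-2-[3,4-bis(benzyloxy)phenyl]-5,7-bis(triisopropylsilyloxy)chroman-3-ol | O[C@@H]1Cc2c(O[Si](C(C)C)(C(C)C)C(C)C)cc(O[Si](C(C)C)(C(C)C)C(C)C)cc2O[C@@H]1c1ccc(OCc2ccccc2)c(OCc2ccccc2)c1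
F6 | step 8 | 3′,4′-di-O-benzyl-(−)-epicatechin (formed as caesium phenoxide, not isolated) | O[C@@H]1Cc2c(O)cc(O)cc2O[C@@H]1c1ccc(OCc2ccccc2)c(OCc2ccccc2)c1
F7 | step 5 | methyl (2R,3S)-2-[3,4-bis(benzyloxy)phenyl]-4,6-bis(triisopropylsilyloxy)-2,3-dihydro-1-benzofuran-3-carboxylate (enantiomer of 7) | COC(=O)[C@H]1c2c(O[Si](C(C)C)(C(C)C)C(C)C)cc(O[Si](C(C)C)(C(C)C)C(C)C)cc2O[C@H]1c1ccc(OCc2ccccc2)c(OCc2ccccc2)c1
F8 | step 3 | {2-{[3,4-bis(benzyloxy)phenyl]methoxy}-4,6-bis(triisopropylsilyloxy)phenyl}(oxo)acetic acid | OC(=O)C(=O)c1c(OCc2ccc(OCc3ccccc3)c(OCc3ccccc3)c2)cc(O[Si](C(C)C)(C(C)C)C(C)C)cc1O[Si](C(C)C)(C(C)C)C(C)C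
F9 | step 3 | methyl {2-{[3,4-bis(benzyloxy)phenyl]methoxy}-4,6-bis(triisopropylsilyloxy)phenyl}(oxo)acetate | COC(=O)C(=O)c1c(OCc2ccc(OCc3ccccc3)c(OCc3ccccc3)c2)cc(O[Si](C(C)C)(C(C)C)C(C)C)cc1O[Si](C(C)C)(C(C)C)C(C)C
F10 | step 3 | methyl {2-{[3,4-bis(benzyloxy)phenyl]methoxy}-4,6-bis(triisopropylsilyloxy)phenyl}[(4-methylbenzenesulfonyl)hydrazinylidene]acetate | COC(=O)C(=NNS(=O)(=O)c1ccc(C)cc1)c1c(OCc2ccc(OCc3ccccc3)c(OCc3ccccc3)c2)cc(O[Si](C(C)C)(C(C)C)C(C)C)cc1O[Si](C(C)C)(C(C)C)C(C)C
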